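**Retrosynthetic overview**
1. Target 23 ⇐ 14‑hydroxy precursor 22 (the enol ether is made last by dehydration) ⇐ 21, whose ring D comes from a Meyer–Schuster / 5‑endo oxa‑Michael cascade on alkynediol 19 (C12=O and C9–O–C13 in one operation).
2. 19 ⇐ tricyclic 3,9‑diketo‑19,6β‑olide 12 + ethynyl carbinol 16 (ring E pre‑formed from 1,4‑anhydro‑L‑threitol; C13 fixed there, C14 is a traceless relay).
3. 12 ⇐ carboxylate‑directed C6–H lactonisation (ring C) of the 4β‑acid from diketo ester 10 ⇐ ozonolysis of methylene compound 9.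
4. 9 ⇐ acyclic alkynyl β‑keto ester 8 by one Mn(III) radical 6‑endo/6‑exo‑dig bicyclisation (rings A+B; C4, C5, C10); 8 ⇐ (R)‑citronellal (C8) + tert‑butyl 2‑methylacetoacetate.
5. Ring order: A+B (step 5) → C (step 7) → D (step 12); E enters saturated (steps 8–10) and is desaturated in step 14.

Assumption: decalin compounds are named with labdane numbering (C17 = 8‑Me, C18 = 4α‑Me, C19 = 4β carbonyl carbon, C20 = 10β‑Me; α/β relative to C20); (3S,4S)‑tetrahydrofuran‑3,4‑diol 13 and tert‑butyl 2‑methylacetoacetate 6 are taken as purchasable.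

**Route**

Step 1
Reactants: 1 (R)-citronellal
Product: 3 (3R)-3,7-dimethyloct-6-en-1-yne, via enol nonaflate 2 (not isolated)
Conditions: C4F9SO2F, phosphazene base P2‑Et (2.5 equiv), DMF, −20 °C → rt
Reagents that add atoms: none
Why: One‑pot enol nonaflation/β‑elimination (aldehyde‑to‑alkyne "dehydration") turns RCH2CHO into RC≡CH without changing the carbon count, and the C3 stereocentre (future C8) is β to the carbonyl, not enolisable, and is carried through unchanged.

Step 2
Reactants: 3 (3R)-3,7-dimethyloct-6-en-1-yne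
Product: 4 (2E,6R)-2,6-dimethyloct-2-en-7-yn-1-ol
Conditions: SeO2 (cat.), t‑BuOOH, CH2Cl2, 0 °C → rt
Reagents that add atoms: tert-butyl hydroperoxide CC(C)(C)OO
Why: SeO2/t‑BuOOH allylic oxidation (ene then [2,3]‑sigmatropic shift) hydroxylates the (E)‑methyl of the trisubstituted alkene selectively, and the terminal alkyne is far less reactive.

Step 3
Reactants: 4 (2E,6R)-2,6-dimethyloct-2-en-7-yn-1-ol
Product: 5 (2E,6R)-1-bromo-2,6-dimethyloct-2-en-7-yne
Conditions: CBr4, PPh3, CH2Cl2, 0 °C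
Reagents that add atoms: carbon tetrabromide BrC(Br)(Br)Br
Why: Appel bromination is an SN2 displacement at the primary allylic carbon, so alkene geometry and the remote stereocentre are kept.

Step 4
Reactants: 5 (2E,6R)-1-bromo-2,6-dimethyloct-2-en-7-yne; 6 tert-butyl 2-methyl-3-oxobutanoate
Product: 8 tert-butyl (6E,10R)-2,6,10-trimethyl-3-oxododec-6-en-11-ynoate, via dianion 7 (not isolated)
Conditions: 6, NaH then n‑BuLi, THF, 0 °C; then 5, 0 °C → rt; aq NH4Cl
Reagents that add atoms: none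
Why: Weiler dianion alkylation: the γ‑carbanion is the most nucleophilic site and displaces the allylic bromide by SN2 faster than it deprotonates the alkyne; C2 of 8 is an enolisable epimer mixture of no consequence.

Step 5
Reactants: 8 tert-butyl (6E,10R)-2,6,10-trimethyl-3-oxododec-6-en-11-ynoate
Product: 9 tert-butyl (1R,4aS,6R,8aR)-1,4a,6-trimethyl-5-methylidene-2-oxodecahydronaphthalene-1-carboxylate
Conditions: Mn(OAc)3·2H2O (2.2 equiv), degassed EtOH/AcOH 9:1, 40 °C; chromatography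
Reagents that add atoms: none
Why: Mn(III)‑based oxidative free‑radical polyene cyclisation: the α‑keto‑ester radical closes 6‑endo‑trig and the tertiary C10 radical then closes 6‑exo‑dig through a chair–chair array, the vinyl radical taking H from ethanol; the chair transition state puts the ester axial (C19 β) and gives the trans ring fusion (10β‑Me, 5α‑H), and the absolute sense is selected by the (R)‑C8 centre, because only the C5 epimer that keeps the C8 methyl equatorial closes ring B efficiently (the mismatched radical, with axial methyl syn to the C10 methyl, is diverted and separated, so at most about half of the material can give 9).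

Step 6
Reactants: 9 tert-butyl (1R,4aS,6R,8aR)-1,4a,6-trimethyl-5-methylidene-2-oxodecahydronaphthalene-1-carboxylate
Product: 10 tert-butyl (1R,4aS,6R,8aR)-1,4a,6-trimethyl-2,5-dioxodecahydronaphthalene-1-carboxylate
Conditions: O3, CH2Cl2/MeOH, −78 °C; Me2S
Reagents that add atoms: ozone [O-][O+]=O
Why: Ozonolysis of the only C=C unmasks the C9 ketone; the 8α‑methyl is already equatorial (thermodynamic), so the now enolisable C8 is not at risk.

Step 7
Reactants: 10 tert-butyl (1R,4aS,6R,8aR)-1,4a,6-trimethyl-2,5-dioxodecahydronaphthalene-1-carboxylate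
Product: 12 3,9-dioxo-11,12,13,14,15,16-hexanorlabdan-19,6β-olide, via keto acid 11 (not isolated)
Conditions: TFA/CH2Cl2, 0 °C, evaporate cold; then [Mn(TIPS‑pdp)(OTf)2] (2 mol %), H2O2 (slow addition), CF3CH2OH, 0 °C
Reagents that add atoms: none
Why: Acidolysis (E1 loss of isobutene) frees the 4β‑axial acid, which directs a Mn‑catalysed γ‑C(sp3)–H lactonisation (carboxylate‑bound Mn‑oxo, H abstraction, carboxylate rebound); only the 1,3‑diaxial 6β‑H is within reach, so C6 is set as the 19,6β‑olide, and telescoping avoids isolating the β‑keto acid.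

Step 8
Reactants: 13 (3S,4S)-tetrahydrofuran-3,4-diol
Product: 14 (3S,4S)-4-(tert-butyldiphenylsilyloxy)tetrahydrofuran-3-ol
Conditions: NaH (1.0 equiv), THF, 0 °C; TBDPSCl (1.0 equiv)
Reagents that add atoms: tert-butyl(chloro)diphenylsilane CC(C)(C)[Si](Cl)(c1ccccc1)c1ccccc1
Why: Monosilylation of a C2‑symmetric diol through its mono‑sodium alkoxide; the two hydroxyls are equivalent, so there is no regiochemical issue.

Step 9
Reactants: 14 (3S,4S)-4-(tert-butyldiphenylsilyloxy)tetrahydrofuran-3-ol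
Product: 15 (4S)-4-(tert-butyldiphenylsilyloxy)dihydrofuran-3(2H)-one
Conditions: Dess–Martin periodinane, CH2Cl2, rt
Reagents that add atoms: none
Why: Dess–Martin oxidation is neutral and leaves the α‑silyloxy stereocentre unepimerised.

Step 10
Reactants: 15 (4S)-4-(tert-butyldiphenylsilyloxy)dihydrofuran-3(2H)-one
Product: 16 (3R,4S)-4-(tert-butyldiphenylsilyloxy)-3-ethynyltetrahydrofuran-3-ol
Conditions: HC≡CMgBr, THF, −78 → 0 °C; aq NH4Cl; chromatography
Reagents that add atoms: ethynylmagnesium bromide C#C[Mg]Br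
Why: Grignard 1,2‑addition to the cyclic α‑silyloxy ketone occurs anti to the bulky OTBDPS group (Felkin‑type substrate control), setting the quaternary carbinol that becomes C13 with OH cis to the silyloxy group; the minor epimer is removed.

Step 11
Reactants: 12 3,9-dioxo-11,12,13,14,15,16-hexanorlabdan-19,6β-olide; 16 (3R,4S)-4-(tert-butyldiphenylsilyloxy)-3-ethynyltetrahydrofuran-3-ol
Product: 19 9α-{[(3R,4S)-4-(tert-butyldiphenylsilyloxy)-3-hydroxytetrahydrofuran-3-yl]ethynyl}-9β-hydroxy-3-oxo-11,12,13,14,15,16-hexanorlabdan-19,6β-olide, via lithium enolate 17 (not isolated), via dilithio acetylide 18 (not isolated)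
Conditions: 12, LiHMDS (1.05 equiv), THF, −78 °C; 16, n‑BuLi (2 equiv), THF, −78 °C, then CeCl3; combine, −78 → −30 °C; aq NH4Cl
Reagents that add atoms: none
Why: The C3 ketone is masked in situ as its lithium enolate (C2–H2 is the only kinetically accessible α‑position), and the cerium acetylide then adds 1,2 to the hindered C9 ketone (organocerium alkynylation) from the axial α face away from the 10β‑methyl; the resulting C9 configuration is erased in step 12.

Step 12
Reactants: 19 9α-{[(3R,4S)-4-(tert-butyldiphenylsilyloxy)-3-hydroxytetrahydrofuran-3-yl]ethynyl}-9β-hydroxy-3-oxo-11,12,13,14,15,16-hexanorlabdan-19,6β-olide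
Product: 21 (13R,14S)-14-(tert-butyldiphenylsilyloxy)-9α,13:15,16-diepoxy-3,12-dioxolabdan-19,6β-olide, via hydroxy enone 20 (not isolated)
Conditions: Bu4NReO4 (10 mol %), TsOH·H2O (20 mol %), CH2Cl2, rt → 40 °C
Reagents that add atoms: none
Why: Perrhenate/acid‑catalysed Meyer–Schuster rearrangement transposes the more ionisable C9 hydroxyl to C12 (the C13 carbinol is deactivated by two β‑oxygens), and the α′‑hydroxy enone closes by acid‑catalysed 5‑endo oxa‑Michael addition (the classical alkyne‑1,4‑diol → tetrahydrofuran‑3‑one conversion); the 13‑oxygen adds to C9 axially from the α face anti to the 10β‑methyl and, the addition being reversible, the thermodynamic 9α‑O spiro centre with equatorial C11 results, C13 being untouched.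

Step 13
Reactants: 21 (13R,14S)-14-(tert-butyldiphenylsilyloxy)-9α,13:15,16-diepoxy-3,12-dioxolabdan-19,6β-olide
Product: 22 (13R,14S)-9α,13:15,16-diepoxy-14-hydroxy-3,12-dioxolabdan-19,6β-olide
Conditions: HF·pyridine, THF/pyridine, 0 °C → rt
Reagents that add atoms: none
Why: Fluoride desilylation in a weakly acidic medium, chosen because a basic medium could trigger retro‑aldol cleavage of the β‑hydroxy ketone (C12=O/C14–OH) and scramble C13.

Step 14
Reactants: 22 (13R,14S)-9α,13:15,16-diepoxy-14-hydroxy-3,12-dioxolabdan-19,6β-olide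
Product: 23 (13S)-9α,13:15,16-diepoxy-3,12-dioxolabd-14-en-19,6β-olide
Conditions: Martin sulfurane Ph2S[OC(CF3)2Ph]2 (2 equiv), CH2Cl2, 0 °C → rt; Et3N quench
Reagents that add atoms: none
Why: Martin sulfurane dehydration (alkoxysulfonium formation then E2) can only remove a C15 hydrogen because C13 is quaternary, so the 14,15‑enol ether forms regiospecifically under neutral conditions; the relay centre C14 disappears and no other centre is touched (the C13 descriptor changes from R to S only through CIP priorities).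

**Compound list**
1 | (R)-citronellal, (3R)-3,7-dimethyloct-6-enal | CC(C)=CCC[C@@H](C)CC=O | starting material
2 | (3R)-3,7-dimethylocta-1,6-dien-1-yl nonafluorobutane-1-sulfonate (E/Z) | CC(C)=CCC[C@@H](C)C=COS(=O)(=O)C(F)(F)C(F)(F)C(F)(F)C(F)(F)F | intermediate (not isolated)
3 | (3R)-3,7-dimethyloct-6-en-1-yne | CC(C)=CCC[C@@H](C)C#C | intermediate
4 | (2E,6R)-2,6-dimethyloct-2-en-7-yn-1-ol | OC/C(C)=C/CC[C@@H](C)C#C | intermediate
5 | (2E,6R)-1-bromo-2,6-dimethyloct-2-en-7-yne | BrC/C(C)=C/CC[C@@H](C)C#C | intermediate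
6 | tert-butyl 2-methyl-3-oxobutanoate | CC(=O)C(C)C(=O)OC(C)(C)C | starting material
7 | sodium lithium dianion of 6 | [Na+].[Li+].C=C([O-])C(C)=C([O-])OC(C)(C)C | intermediate (not isolated)
8 | tert-butyl (6E,10R)-2,6,10-trimethyl-3-oxododec-6-en-11-ynoate (C2 epimers) | CC(C(=O)OC(C)(C)C)C(=O)CC/C(C)=C/CC[C@@H](C)C#C | intermediate
9 | tert-butyl (1R,4aS,6R,8aR)-1,4a,6-trimethyl-5-methylidene-2-oxodecahydronaphthalene-1-carboxylate (tert-butyl 3-oxo-12,13,14,15,16-pentanorlabd-9(11)-en-19-oate) | C[C@@H]1CC[C@H]2[C@@](C)(C(=O)OC(C)(C)C)C(=O)CC[C@]2(C)C1=C | intermediate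
10 | tert-butyl (1R,4aS,6R,8aR)-1,4a,6-trimethyl-2,5-dioxodecahydronaphthalene-1-carboxylate | C[C@@H]1CC[C@H]2[C@@](C)(C(=O)OC(C)(C)C)C(=O)CC[C@]2(C)C1=O | intermediate
11 | (1R,4aS,6R,8aR)-1,4a,6-trimethyl-2,5-dioxodecahydronaphthalene-1-carboxylic acid | C[C@@H]1CC[C@H]2[C@@](C)(C(=O)O)C(=O)CC[C@]2(C)C1=O | intermediate (not isolated)
12 | 3,9-dioxo-11,12,13,14,15,16-hexanorlabdan-19,6β-olide (4α-Me, 5α-H, 8α-Me, 10β-Me) | C[C@@H]1C[C@H]2OC(=O)[C@@]3(C)C(=O)CC[C@@](C)([C@@H]23)C1=O | intermediate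
13 | (3S,4S)-tetrahydrofuran-3,4-diol (1,4-anhydro-L-threitol) | O[C@H]1COC[C@@H]1O | starting material
14 | (3S,4S)-4-(tert-butyldiphenylsilyloxy)tetrahydrofuran-3-ol | O[C@H]1COC[C@@H]1O[Si](c1ccccc1)(c1ccccc1)C(C)(C)C | intermediate
15 | (4S)-4-(tert-butyldiphenylsilyloxy)dihydrofuran-3(2H)-one | O=C1COC[C@@H]1O[Si](c1ccccc1)(c1ccccc1)C(C)(C)C | intermediate
16 | (3R,4S)-4-(tert-butyldiphenylsilyloxy)-3-ethynyltetrahydrofuran-3-ol (OH cis to OSi) | C#C[C@@]1(O)COC[C@@H]1O[Si](c1ccccc1)(c1ccccc1)C(C)(C)C | intermediate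
17 | lithium C2–C3 enolate of 12 | [Li+].C[C@@H]1C[C@H]2OC(=O)[C@@]3(C)C([O-])=CC[C@@](C)([C@@H]23)C1=O | intermediate (not isolated)
18 | dilithium alkoxide–acetylide of 16 (transmetallated to Ce(III)) | [Li+].[Li+].[C-]#C[C@@]1([O-])COC[C@@H]1O[Si](c1ccccc1)(c1ccccc1)C(C)(C)C | intermediate (not isolated)
19 | 9α-{[(3R,4S)-4-(tert-butyldiphenylsilyloxy)-3-hydroxytetrahydrofuran-3-yl]ethynyl}-9β-hydroxy-3-oxo-11,12,13,14,15,16-hexanorlabdan-19,6β-olide | C[C@@H]1C[C@H]2OC(=O)[C@@]3(C)C(=O)CC[C@@](C)([C@@H]23)[C@]1(O)C#C[C@@]1(O)COC[C@@H]1O[Si](c1ccccc1)(c1ccccc1)C(C)(C)C | intermediate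
20 | (13R,14S)-14-(tert-butyldiphenylsilyloxy)-13-hydroxy-15,16-epoxy-3,12-dioxolabd-9(11)-en-19,6β-olide (E/Z) | C[C@@H]1C[C@H]2OC(=O)[C@@]3(C)C(=O)CC[C@@](C)([C@@H]23)C1=CC(=O)[C@@]1(O)COC[C@@H]1O[Si](c1ccccc1)(c1ccccc1)C(C)(C)C | intermediate (not isolated)
21 | (13R,14S)-14-(tert-butyldiphenylsilyloxy)-9α,13:15,16-diepoxy-3,12-dioxolabdan-19,6β-olide | C[C@@H]1C[C@H]2OC(=O)[C@@]3(C)C(=O)CC[C@@](C)([C@@H]23)[C@@]12CC(=O)[C@@]1([C@@H](O[Si](c3ccccc3)(c3ccccc3)C(C)(C)C)COC1)O2 | intermediate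
22 | (13R,14S)-9α,13:15,16-diepoxy-14-hydroxy-3,12-dioxolabdan-19,6β-olide | C[C@@H]1C[C@H]2OC(=O)[C@@]3(C)C(=O)CC[C@@](C)([C@@H]23)[C@@]12CC(=O)[C@@]1([C@@H](O)COC1)O2 | intermediate
23 | (13S)-9α,13:15,16-diepoxy-3,12-dioxolabd-14-en-19,6β-olide (CNP0143138.1) | C[C@@H]1C[C@H]2OC(=O)[C@@]3(C)C(=O)CC[C@@](C)([C@@H]23)[C@@]12CC(=O)[C@@]1(C=COC1)O2 | target

**Totals**
Total step count: 14. Longest linear sequence: 11 steps (steps 1–7, then 11–14); the side branch to 16 is 3 steps (8–10).

**Steps most likely to fail, with fallbacks**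

Step 5 (radical bicyclisation). The first ring closure is not itself controlled by the remote C8 centre, so the yield of 9 is capped and the 6‑exo‑dig closure of a tertiary radical may be slow. The fallback sets out from 8 and returns at 10. Compound 8 is α‑brominated (NBS, cat. Mg(ClO4)2, MeCN, 0 °C) to tert-butyl (6E,10R)-2-bromo-2,6,10-trimethyl-3-oxododec-6-en-11-ynoate F1. F1 is cyclised by bromine‑atom‑transfer radical bicyclisation under chiral Lewis‑acid control (Mg(ClO4)2 with the C8‑matched tert‑butyl‑bisoxazoline antipode, Et3B/O2, toluene, −78 °C), in which the chelated radical is attacked on one enantioface, giving tert-butyl (1R,4aS,6R,8aR)-5-(bromomethylidene)-1,4a,6-trimethyl-2-oxodecahydronaphthalene-1-carboxylate F2. Ozonolysis of F2 (O3, then Me2S) gives 10 directly.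

Step 7 (directed C–H lactonisation). Baeyer–Villiger oxidation of the ketones, decarboxylation of the β‑keto acid or wrong‑site oxidation could compete. The fallback sets out from 10 and returns at 12. After TFA cleavage the acid 11 is isolated cold and converted through its acid chloride ((COCl)2, cat. DMF, then NH3) into (1R,4aS,6R,8aR)-1,4a,6-trimethyl-2,5-dioxodecahydronaphthalene-1-carboxamide F3. A Hofmann–Löffler–Freytag‑type sequence (PhI(OAc)2, I2, visible light, CH2Cl2) generates the amidyl radical, which abstracts the 1,3‑diaxial 6β‑H; iodination at C6 and O‑cyclisation give 19-imino-19,6β-epoxy-11,12,13,14,15,16-hexanorlabdane-3,9-dione F4. Mild aqueous acid hydrolyses F4 to 12.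

Step 12 (Meyer–Schuster / oxa‑Michael). The wrong hydroxyl could transpose (giving the C11 ketone), or Rupe elimination or a methyl shift from C10 could intervene. The fallback sets out from 16 (with 12) and returns at 21; it delivers oxygen to C12 intramolecularly instead of by ionisation. Compound 16 is silylated (TESOTf, 2,6‑lutidine) to (3R,4S)-4-(tert-butyldiphenylsilyloxy)-3-ethynyl-3-(triethylsilyloxy)tetrahydrofuran F5. Its cerium acetylide is added to enolate 17 as in step 11 to give the 13‑O‑triethylsilyl analogue of 19 F6. The 9‑hydroxyl is acetylated (Ac2O, DMAP, Et3N, 40 °C) to the 9β‑acetate of F6 F7. Gold(I)‑catalysed [3,3] acyloxy shift (Ph3PAuNTf2, wet butanone) moves oxygen from C9 to C12 only and, after hydrolysis of the allenyl acetate, gives the 13‑O‑triethylsilyl analogue of 20 F8. TsOH·H2O in wet THF removes the triethylsilyl group and closes ring D to 21.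

**Further compounds**
F1 | step 5 | tert-butyl (6E,10R)-2-bromo-2,6,10-trimethyl-3-oxododec-6-en-11-ynoate | CC(Br)(C(=O)OC(C)(C)C)C(=O)CC/C(C)=C/CC[C@@H](C)C#C
F2 | step 5 | tert-butyl (1R,4aS,6R,8aR)-5-(bromomethylidene)-1,4a,6-trimethyl-2-oxodecahydronaphthalene-1-carboxylate | C[C@@H]1CC[C@H]2[C@@](C)(C(=O)OC(C)(C)C)C(=O)CC[C@]2(C)C1=CBr
F3 | step 7 | (1R,4aS,6R,8aR)-1,4a,6-trimethyl-2,5-dioxodecahydronaphthalene-1-carboxamide | C[C@@H]1CC[C@H]2[C@@](C)(C(N)=O)C(=O)CC[C@]2(C)C1=O
F4 | step 7 | 19-imino-19,6β-epoxy-11,12,13,14,15,16-hexanorlabdane-3,9-dione | C[C@@H]1C[C@H]2OC(=N)[C@@]3(C)C(=O)CC[C@@](C)([C@@H]23)C1=O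
F5 | step 12 | (3R,4S)-4-(tert-butyldiphenylsilyloxy)-3-ethynyl-3-(triethylsilyloxy)tetrahydrofuran | C#C[C@@]1(O[Si](CC)(CC)CC)COC[C@@H]1O[Si](c1ccccc1)(c1ccccc1)C(C)(C)C
F6 | step 12 | 13-O-triethylsilyl analogue of 19 | C[C@@H]1C[C@H]2OC(=O)[C@@]3(C)C(=O)CC[C@@](C)([C@@H]23)[C@]1(O)C#C[C@@]1(O[Si](CC)(CC)CC)COC[C@@H]1O[Si](c1ccccc1)(c1ccccc1)C(C)(C)C
F7 | step 12 | 9β-acetate of F6 | C[C@@H]1C[C@H]2OC(=O)[C@@]3(C)C(=O)CC[C@@](C)([C@@H]23)[C@]1(OC(C)=O)C#C[C@@]1(O[Si](CC)(CC)CC)COC[C@@H]1O[Si](c1ccccc1)(c1ccccc1)C(C)(C)C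
F8 | step 12 | 13-O-triethylsilyl analogue of 20 | C[C@@H]1C[C@H]2OC(=O)[C@@]3(C)C(=O)CC[C@@](C)([C@@H]23)C1=CC(=O)[C@@]1(O[Si](CC)(CC)CC)COC[C@@H]1O[Si](c1ccccc1)(c1ccccc1)C(C)(C)C
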